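**Plan**

1. Locants (cyclohexenone numbering): C1 C=O, C2 C–CH2OH, C3 =CH, C4 CH–O-propanoyl, C5 CH–isopropyl, C6 CH–O-enoate. The retrosynthesis cuts, in order: the two O–Si bonds; the C4–O propanoate bond (with inversion); the isopropyl C–H bonds back to isopropenyl; the ring bond C4–C5 (carbonyl-ene); the furan C–O bond that re-closes the resulting (Z)-4-oxo-2-enal to a 2,3-disubstituted furan; the enoate ester C–O bond; the furan–carbinol C–C bond.
2. Enabling feature: C4(–O)–C3=C2–C1(=O) of the ring is an oxidatively opened furan. The furan oxygen becomes the C1 carbonyl oxygen, furan C5 becomes the aldehyde carbon C4, and the furan ring fixes the Z geometry of C2=C3. C5 with its isopropyl group is the CH carbon of a CH=C(CH3)2 ene donor whose allylic methyl groups supply the hydrogen that passes to the aldehyde oxygen.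
3. Forward: furan-3-ylmethanol is silylated, metalated at C2 and added to prenal (sets C6). Esterification with the silyl-protected side-chain acid (Wittig, saponification) joins the two fragments. NBS opens the furan, the Me2AlCl carbonyl-ene reaction closes the only carbocycle, and hydrogenation, Mitsunobu propanoylation and desilylation finish the route.
4. Stereochemistry: C6 comes from the ligand-controlled furylzinc addition. C5 and C4 follow from C6 in the ene transition state (1,3-allylic strain, s-trans enal; all-trans ring). C4 is then inverted by the Mitsunobu step, which places the propanoate cis to isopropyl. The E enoate comes from the Wittig reaction.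

Key step: step 7

Remark: the target is read as the (4S,5S,6R)-cyclohexenone, with the propanoate cis and the enoate trans to the isopropyl group; furan-3-ylmethanol, prenal, (tert-butyldimethylsilyloxy)acetaldehyde and the stabilised ylide are taken as commercial (TBS = tert-butyldimethylsilyl).

**Step 1**
Reactants: 1 furan-3-ylmethanol
Product: 2 tert-butyl(furan-3-ylmethoxy)dimethylsilane
Conditions: TBSCl, imidazole, CH2Cl2, 0 °C to rt
Reagents that add atoms: tert-butyldimethylsilyl chloride (TBSCl), CC(C)(C)[Si](C)(C)Cl
Why: Imidazole-assisted silylation of a primary alcohol is routine and involves no stereocentre.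

**Step 2**
Reactants: 2 tert-butyl(furan-3-ylmethoxy)dimethylsilane; 3 3-methylbut-2-enal (prenal)
Product: 6 (1R)-1-{3-[(tert-butyldimethylsilyloxy)methyl]furan-2-yl}-3-methylbut-2-en-1-ol, via 2-lithiofuran 4 (not isolated), via furyl(ethyl)zinc 5 (not isolated)
Conditions: n-BuLi, t-BuOMe, −78 to 0 °C (no HMPA); EtZnCl, −78 to 0 °C; TEEDA (N,N,N′,N′-tetraethylethylenediamine), toluene; (−)-MIB [(2S)-3-exo-morpholinoisoborneol] (10 mol %), then 3, 0 °C; aq. NH4Cl
Reagents that add atoms: n-butyllithium (n-BuLi), [Li]CCCC; ethylzinc chloride (EtZnCl), CC[Zn]Cl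
Why: The CH2OSi oxygen directs lithiation to furan C2 (directed metalation, kept cold and HMPA-free to prevent 1,4 O-to-C silyl migration), transmetalation gives the mixed furyl(ethyl)zinc, and the amino-alcohol-catalysed asymmetric aryl transfer to aldehydes with (−)-MIB is expected to deliver the furyl group in a 1,2-sense to the Si face of prenal, which sets the (R)-carbinol centre (future C6), the lithium and ethylzinc units being lost again on work-up.

**Step 3**
Reactants: 7 (tert-butyldimethylsilyloxy)acetaldehyde; 8 ethyl 2-(triphenylphosphoranylidene)propanoate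
Product: 9 ethyl (2E)-4-(tert-butyldimethylsilyloxy)-2-methylbut-2-enoate
Conditions: CH2Cl2, rt
Reagents that add atoms: none
Why: A Wittig reaction with a stabilised, α-methyl ylide should give the trisubstituted enoate with the ester trans to the CH2OSi chain (E).

**Step 4**
Reactants: 9 ethyl (2E)-4-(tert-butyldimethylsilyloxy)-2-methylbut-2-enoate
Product: 10 (2E)-4-(tert-butyldimethylsilyloxy)-2-methylbut-2-enoic acid
Conditions: LiOH, THF/MeOH/H2O, 0 °C to rt; then aq. HCl to pH 4, 0 °C
Reagents that add atoms: lithium hydroxide, [Li+].[OH-]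
Why: Saponification of the ethyl ester should leave the primary TBS ether and the E double bond intact under cold aqueous base and brief mild acidification.

**Step 5**
Reactants: 6 (1R)-1-{3-[(tert-butyldimethylsilyloxy)methyl]furan-2-yl}-3-methylbut-2-en-1-ol; 10 (2E)-4-(tert-butyldimethylsilyloxy)-2-methylbut-2-enoic acid
Product: 11 (1R)-1-{3-[(tert-butyldimethylsilyloxy)methyl]furan-2-yl}-3-methylbut-2-en-1-yl (2E)-4-(tert-butyldimethylsilyloxy)-2-methylbut-2-enoate
Conditions: DCC, DMAP (cat.), CH2Cl2, 0 °C to rt; chromatography on Et3N-deactivated silica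
Reagents that add atoms: none
Why: Steglich esterification forms the acyl–O bond under non-acidic conditions, so the ionisable furfuryl/allyl C–O bond is not broken and the carbinol configuration is retained.

**Step 6**
Reactants: 11 (1R)-1-{3-[(tert-butyldimethylsilyloxy)methyl]furan-2-yl}-3-methylbut-2-en-1-yl (2E)-4-(tert-butyldimethylsilyloxy)-2-methylbut-2-enoate
Product: 12 (2Z,5R)-3-[(tert-butyldimethylsilyloxy)methyl]-7-methyl-1,4-dioxoocta-2,6-dien-5-yl (2E)-4-(tert-butyldimethylsilyloxy)-2-methylbut-2-enoate
Conditions: NBS (1.05 equiv), NaHCO3, acetone/H2O (10:1), −20 °C; crude product used at once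
Reagents that add atoms: water, O
Why: Oxidative furan ring opening (bromination at the free α-position, hydration, loss of HBr) should unmask the furan as the (Z)-4-oxo-2-enal with the Z geometry inherited from the ring; the furan is far more nucleophilic than the trisubstituted alkene or the enoate, and the acylated carbinol cannot divert into an Achmatowicz pyranone.

**Step 7**
Reactants: 12 (2Z,5R)-3-[(tert-butyldimethylsilyloxy)methyl]-7-methyl-1,4-dioxoocta-2,6-dien-5-yl (2E)-4-(tert-butyldimethylsilyloxy)-2-methylbut-2-enoate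
Product: 13 (4R,5S,6R)-2-[(tert-butyldimethylsilyloxy)methyl]-4-hydroxy-6-{[(2E)-4-(tert-butyldimethylsilyloxy)-2-methylbut-2-enoyl]oxy}-5-(prop-1-en-2-yl)cyclohex-2-en-1-one
Conditions: Me2AlCl (3 equiv), CH2Cl2, −78 to −40 °C; then H2O, aq. potassium sodium tartrate
Reagents that add atoms: none
Why: Proposed new method: Me2AlCl binds the aldehyde oxygen of 12, the CH carbon of the 2-methylprop-1-enyl group (future C5) bonds to the aldehyde carbon (future C4) while a hydrogen of an allylic methyl group passes to that oxygen through a six-centre array, and the aluminium alkoxide of 13, now carrying an isopropenyl group, forms with loss of methane. The closest known reaction type is the Lewis-acid-promoted intramolecular carbonyl-ene cyclisation of 7-methyloct-6-enal-type aldehydes (citronellal to isopulegol) together with Me2AlCl-mediated ene reactions of aldehydes; not yet shown is a furan-derived (Z)-4-oxo-2-enal as the enophile, which is argued to react because its aldehyde is the most Lewis-basic and, through the conjugated keto group, an unusually electron-poor carbonyl, and because the Z double bond inherited from the furan holds it next to the alkene. The six-membered carbocycle closes in the 6-exo-trig mode at the C=O group, the reacting C=C bond likewise lying outside the new ring. C5 is controlled by the existing C6 centre, because to avoid 1,3-allylic strain with the cis methyl group the C6–H bond eclipses the alkene, the acyloxy group sits pseudo-equatorial and the new bond forms trans to it; C4 is controlled by the s-trans geometry of the aluminium-complexed enal, which turns the oxygen outward into a pseudo-equatorial position trans to the isopropenyl group. The step needs chemoselectivity for the aldehyde over conjugate attack at C3 and over the ketone, secured because attack at C3 would be a 5-endo-trig closure and attack on the ketone would give a three-membered ring, and it needs bonding through the CH rather than the C(CH3)2 carbon, secured by the polarisation of the trisubstituted alkene toward its tertiary carbon; low temperature and the proton-scavenging Me–Al bonds should suppress Z-to-E isomerisation and chloride capture.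

**Step 8**
Reactants: 13 (4R,5S,6R)-2-[(tert-butyldimethylsilyloxy)methyl]-4-hydroxy-6-{[(2E)-4-(tert-butyldimethylsilyloxy)-2-methylbut-2-enoyl]oxy}-5-(prop-1-en-2-yl)cyclohex-2-en-1-one
Product: 14 (4R,5S,6R)-2-[(tert-butyldimethylsilyloxy)methyl]-4-hydroxy-6-{[(2E)-4-(tert-butyldimethylsilyloxy)-2-methylbut-2-enoyl]oxy}-5-(propan-2-yl)cyclohex-2-en-1-one
Conditions: H2 (1 atm), RhCl(PPh3)3 (10 mol %), benzene, rt
Reagents that add atoms: none
Why: Homogeneous hydrogenation with RhCl(PPh3)3 should reduce the 1,1-disubstituted isopropenyl alkene and leave the trisubstituted, conjugated enone and enoate double bonds alone (as in the carvone to carvotanacetone reduction), with no stereocentre created or touched.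

**Step 9**
Reactants: 14 (4R,5S,6R)-2-[(tert-butyldimethylsilyloxy)methyl]-4-hydroxy-6-{[(2E)-4-(tert-butyldimethylsilyloxy)-2-methylbut-2-enoyl]oxy}-5-(propan-2-yl)cyclohex-2-en-1-one
Product: 15 (4S,5S,6R)-2-[(tert-butyldimethylsilyloxy)methyl]-6-{[(2E)-4-(tert-butyldimethylsilyloxy)-2-methylbut-2-enoyl]oxy}-4-(propanoyloxy)-5-(propan-2-yl)cyclohex-2-en-1-one
Conditions: EtCO2H, PPh3, DIAD, toluene, 0 °C to rt
Reagents that add atoms: propanoic acid, CCC(=O)O
Why: In the Mitsunobu reaction the pseudo-equatorial allylic alcohol is activated as its alkoxyphosphonium salt and displaced by propanoate in an SN2 step with inversion at C4, giving the propanoate cis to isopropyl; the equatorial leaving group has no antiperiplanar hydrogen, which disfavours E2 elimination, and SN2′ attack at the electron-poor enone α-carbon is disfavoured.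

**Step 10**
Reactants: 15 (4S,5S,6R)-2-[(tert-butyldimethylsilyloxy)methyl]-6-{[(2E)-4-(tert-butyldimethylsilyloxy)-2-methylbut-2-enoyl]oxy}-4-(propanoyloxy)-5-(propan-2-yl)cyclohex-2-en-1-one
Product: 16 (4S,5S,6R)-2-(hydroxymethyl)-6-{[(2E)-4-hydroxy-2-methylbut-2-enoyl]oxy}-4-(propanoyloxy)-5-(propan-2-yl)cyclohex-2-en-1-one (target, CNP0285949.1)
Conditions: HF·pyridine, pyridine/THF, 0 °C to rt
Reagents that add atoms: none
Why: Buffered fluoride desilylation should cleave both primary TBS ethers without ester cleavage, acyl migration or β-elimination, and no stereocentre is involved.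

**Compound list**

1 | furan-3-ylmethanol | OCc1ccoc1 | starting material
2 | tert-butyl(furan-3-ylmethoxy)dimethylsilane | CC(C)(C)[Si](C)(C)OCc1ccoc1 | intermediate
3 | 3-methylbut-2-enal (prenal) | CC(C)=CC=O | starting material
4 | {3-[(tert-butyldimethylsilyloxy)methyl]furan-2-yl}lithium | [Li]c1occc1CO[Si](C)(C)C(C)(C)C | intermediate
5 | ethyl{3-[(tert-butyldimethylsilyloxy)methyl]furan-2-yl}zinc | CC[Zn]c1occc1CO[Si](C)(C)C(C)(C)C | intermediate
6 | (1R)-1-{3-[(tert-butyldimethylsilyloxy)methyl]furan-2-yl}-3-methylbut-2-en-1-ol | CC(C)=C[C@@H](O)c1occc1CO[Si](C)(C)C(C)(C)C | intermediate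
7 | (tert-butyldimethylsilyloxy)acetaldehyde | O=CCO[Si](C)(C)C(C)(C)C | starting material
8 | ethyl 2-(triphenylphosphoranylidene)propanoate | CCOC(=O)C(C)=P(c1ccccc1)(c1ccccc1)c1ccccc1 | starting material
9 | ethyl (2E)-4-(tert-butyldimethylsilyloxy)-2-methylbut-2-enoate | CCOC(=O)/C(C)=C/CO[Si](C)(C)C(C)(C)C | intermediate
10 | (2E)-4-(tert-butyldimethylsilyloxy)-2-methylbut-2-enoic acid | OC(=O)/C(C)=C/CO[Si](C)(C)C(C)(C)C | intermediate
11 | (1R)-1-{3-[(tert-butyldimethylsilyloxy)methyl]furan-2-yl}-3-methylbut-2-en-1-yl (2E)-4-(tert-butyldimethylsilyloxy)-2-methylbut-2-enoate | CC(C)=C[C@@H](OC(=O)/C(C)=C/CO[Si](C)(C)C(C)(C)C)c1occc1CO[Si](C)(C)C(C)(C)C | intermediate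
12 | (2Z,5R)-3-[(tert-butyldimethylsilyloxy)methyl]-7-methyl-1,4-dioxoocta-2,6-dien-5-yl (2E)-4-(tert-butyldimethylsilyloxy)-2-methylbut-2-enoate | CC(C)=C[C@@H](OC(=O)/C(C)=C/CO[Si](C)(C)C(C)(C)C)C(=O)/C(CO[Si](C)(C)C(C)(C)C)=C\C=O | intermediate
13 | (4R,5S,6R)-2-[(tert-butyldimethylsilyloxy)methyl]-4-hydroxy-6-{[(2E)-4-(tert-butyldimethylsilyloxy)-2-methylbut-2-enoyl]oxy}-5-(prop-1-en-2-yl)cyclohex-2-en-1-one (hydroxy and acyloxy both trans to isopropenyl) | O[C@@H]1C=C(CO[Si](C)(C)C(C)(C)C)C(=O)[C@H](OC(=O)/C(C)=C/CO[Si](C)(C)C(C)(C)C)[C@H]1C(C)=C | intermediate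
14 | (4R,5S,6R)-2-[(tert-butyldimethylsilyloxy)methyl]-4-hydroxy-6-{[(2E)-4-(tert-butyldimethylsilyloxy)-2-methylbut-2-enoyl]oxy}-5-(propan-2-yl)cyclohex-2-en-1-one | O[C@@H]1C=C(CO[Si](C)(C)C(C)(C)C)C(=O)[C@H](OC(=O)/C(C)=C/CO[Si](C)(C)C(C)(C)C)[C@H]1C(C)C | intermediate
15 | (4S,5S,6R)-2-[(tert-butyldimethylsilyloxy)methyl]-6-{[(2E)-4-(tert-butyldimethylsilyloxy)-2-methylbut-2-enoyl]oxy}-4-(propanoyloxy)-5-(propan-2-yl)cyclohex-2-en-1-one | CCC(=O)O[C@H]1C=C(CO[Si](C)(C)C(C)(C)C)C(=O)[C@H](OC(=O)/C(C)=C/CO[Si](C)(C)C(C)(C)C)[C@H]1C(C)C | intermediate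
16 | (4S,5S,6R)-2-(hydroxymethyl)-6-{[(2E)-4-hydroxy-2-methylbut-2-enoyl]oxy}-4-(propanoyloxy)-5-(propan-2-yl)cyclohex-2-en-1-one | CCC(=O)O[C@H]1C=C(CO)C(=O)[C@H](OC(=O)/C(C)=C/CO)[C@H]1C(C)C | target

**Step count and risks**

Total step count: 10. Longest linear sequence: 8 steps (steps 1, 2, 5, 6, 7, 8, 9, 10 from furan-3-ylmethanol; the acid branch, steps 3 and 4, joins at step 5).

Steps most likely to fail:

1. Step 7 (Proposed new method). The risk is that Lewis-acid-promoted Z-to-E isomerisation or oligomerisation of the keto-enal outruns ring closure, or that facial control at the aldehyde is lost. The fallback uses known chemistry, an intramolecular Nozaki–Hiyama allylation. It sets out from 11: SeO2 (cat.)/t-BuOOH in CH2Cl2 should oxidise the E methyl group of the 2-methylprop-1-enyl unit to the (E)-allylic alcohol F1. An Appel reaction (CBr4, PPh3, 0 °C) would then give the allylic bromide F2, and furan opening as in step 6 the bromo keto-enal F3. CrCl2 in THF at 0 °C would convert the allylic bromide into an allylchromium unit that adds through its γ-carbon to the aldehyde via a closed chair transition state. This forms the same ring bond and the isopropenyl group with hydroxy trans to it, and comes back to the route at 13.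

2. Step 9. The risk is slow displacement at the hindered alkoxyphosphonium centre, which leaves room for elimination toward a dienone that aromatises, or for acyl transfer with retention. The fallback sets out from 14: ClCH2SO2Cl/pyridine (0 °C) would give the chloromethanesulfonate F4, a small and highly reactive leaving group. Caesium propanoate (EtCO2Cs) with 18-crown-6 in toluene (60 °C) would displace it with inversion, and the route is rejoined at 15.

3. Step 6. The risk is competing electrophilic bromination of the electron-rich trisubstituted alkene, or acid-promoted Z-to-E isomerisation of the keto-enal during the aqueous procedure. The fallback sets out from 11: dye-sensitised photooxygenation (O2, tetraphenylporphyrin, visible light, CH2Cl2, −78 °C) would add singlet oxygen across the furan to give the [4+2] endoperoxide F5, expected as a mixture of diastereomers at the bicyclic core that converge in the next operation. Me2S (−78 °C to rt) would reduce it to the same (Z)-keto-enal in anhydrous, neutral solution, and the route is rejoined at 12.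

**Further compounds**

F1 | step 7 | (1R,2E)-1-{3-[(tert-butyldimethylsilyloxy)methyl]furan-2-yl}-4-hydroxy-3-methylbut-2-en-1-yl (2E)-4-(tert-butyldimethylsilyloxy)-2-methylbut-2-enoate | OC/C(C)=C/[C@@H](OC(=O)/C(C)=C/CO[Si](C)(C)C(C)(C)C)c1occc1CO[Si](C)(C)C(C)(C)C
F2 | step 7 | (1R,2E)-4-bromo-1-{3-[(tert-butyldimethylsilyloxy)methyl]furan-2-yl}-3-methylbut-2-en-1-yl (2E)-4-(tert-butyldimethylsilyloxy)-2-methylbut-2-enoate | BrC/C(C)=C/[C@@H](OC(=O)/C(C)=C/CO[Si](C)(C)C(C)(C)C)c1occc1CO[Si](C)(C)C(C)(C)C
F3 | step 7 | (2Z,5R,6E)-8-bromo-3-[(tert-butyldimethylsilyloxy)methyl]-7-methyl-1,4-dioxoocta-2,6-dien-5-yl (2E)-4-(tert-butyldimethylsilyloxy)-2-methylbut-2-enoate | BrC/C(C)=C/[C@@H](OC(=O)/C(C)=C/CO[Si](C)(C)C(C)(C)C)C(=O)/C(CO[Si](C)(C)C(C)(C)C)=C\C=O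
F4 | step 9 | (4R,5R,6R)-2-[(tert-butyldimethylsilyloxy)methyl]-4-[(chloromethanesulfonyl)oxy]-6-{[(2E)-4-(tert-butyldimethylsilyloxy)-2-methylbut-2-enoyl]oxy}-5-(propan-2-yl)cyclohex-2-en-1-one | ClCS(=O)(=O)O[C@@H]1C=C(CO[Si](C)(C)C(C)(C)C)C(=O)[C@H](OC(=O)/C(C)=C/CO[Si](C)(C)C(C)(C)C)[C@H]1C(C)C
F5 | step 6 | (1R)-1-{6-[(tert-butyldimethylsilyloxy)methyl]-2,3,7-trioxabicyclo[2.2.1]hept-5-en-1-yl}-3-methylbut-2-en-1-yl (2E)-4-(tert-butyldimethylsilyloxy)-2-methylbut-2-enoate | CC(C)=C[C@@H](OC(=O)/C(C)=C/CO[Si](C)(C)C(C)(C)C)C12OOC(C=C1CO[Si](C)(C)C(C)(C)C)O2
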